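## Structural features

The target is a C40 carotenoid triol: two trimethylcyclohexene end groups joined by a methyl-branched C22 chain with eight E double bonds from C7 to C10' and a C7'≡C8' triple bond conjugated to the C5'=C6' alkene of ring B. Ring A (C1 gem-dimethyl, C2, C3, C4=C5 with the C5 methyl, C6) has a secondary allylic hydroxyl at C3 (S) and a tertiary hydroxyl at C6 (R). C6 is fully substituted (C1, C5, O, C7), and its hydroxyl is cis to the C3 hydroxyl across the C4=C5 alkene; the two stereocentres are separated by C4 and C5 and are not adjacent. Ring B has one remote stereocentre, C3' (R), and a tetrasubstituted C5'=C6' alkene. The fragile parts are the doubly allylic tertiary C6 hydroxyl (ionises with acid), the polyene-yne chromophore (light, oxygen, acid), and the geometry of C9'=C10' next to the alkyne and of the two alkenes made by olefination. The real difficulty is the congested C6 carbinol next to the C1 gem-dimethyl group, whose configuration must be set relative to C3, and only then the polyene. The key step exploits that ring A is the allylic transposition isomer of a ring B type ring with a heteroatom at C4: moving the alkene from C5=C6 to C4=C5 and the heteroatom from C4 to C6 turns one into the other, so both rings can come from one cyclohexenyl enyne.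

## Logic of the disconnections

22 ⇒ 21. Only the O–Si bonds at C3 and C3' are cut. This leaves a final step that is neither acidic nor oxidising. The demand is that fluoride leaves the C6 carbinol and the polyene untouched.

21 ⇒ 16 + 20. The C11=C12 alkene is cut. This splits C40 into C15 and C25 at a disubstituted alkene whose cis isomer is strained and reverts on heating, and brings the sensitive C6 carbinol in late on a small fragment. The forward olefination needs a base too weak to expel the C6 hydroxyl from the ylide.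

20 ⇒ 18 + 19. The C11'=C12' alkene is cut. 19 supplies C12 to C12' with both methyls and three E alkenes in one piece, reducing the ring B half to C15. The forward step must olefinate 19 once only and keep C9'=C10' E.

18 ⇒ 6 and 16 ⇒ 14. The C11'–P and C11–P bonds are cut back to primary allylic alcohols, so both halves use the same operation. It must run without acid and without an allylic cation, for the sake of the C6 carbinol in 14 and the 9'E alkene in 6.

14 ⇒ 13. No skeletal bond is cut: C7=C8 is traced back to an alkyne and the primary hydroxyl to its ester. The propargylic hydroxyl directs a trans hydrometalation, so the alkyne is a stereochemical precursor of the 7E alkene and ties ring A to the enyne chemistry of ring B. One hydride reagent must reduce the alkyne and cleave the ester while sparing the silyl ether.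

13 ⇒ 10. The C6–O bond is cut, the alkene is returned from C4=C5 to C5=C6 and selenium is placed on C4. This replaces the quaternary carbinol stereocentre by a secondary centre next to C3, where relative configuration is easier to set, and makes ring A a derivative of the ring B skeleton. The forward step needs selenium cis to the C3 oxygen, oxidation at selenium only, and a suprafacial shift.

10 ⇒ 9 ⇒ 8 ⇒ 7. C4–Se is cut with inversion to a trans C4–O bond, the carbinol is traced to a ketone and the ketone to the ring methylene. This takes the C4 heteroatom back to a C–H bond of the common enyne. The demands are SN2 rather than ionisation, hydride delivery on the correct face, and C–H oxidation at C4 rather than at a methyl group or at C11. For the last reason the primary oxygen is an acyl ester and not a p-methoxybenzyl ether, whose benzylic and allylic ether hydrogens would not survive the oxidant.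

7 ⇒ 6 ⇒ 4 + 5. The ester C–O bond and then the C6–C7 bond between ring and chain are cut. 6 serves both halves of the molecule. The coupling must work at a hindered tetrasubstituted enol triflate and retain the geometry of 5.

4 ⇒ 2 ⇒ 1. The enol O–S bond and the O–Si bond are cut. The C4 stereocentre of 1 becomes C3 and C3' of the target, and its C6 stereocentre is expendable. Enolisation is unambiguous because only one α-carbon carries hydrogen.

## Other disconnections considered

Alternative 1: The cut removes the C13' methyl and the C14'–C15' bond. The ring B C18 dienediyne A1 would undergo Cp2ZrCl2-catalysed syn methylalumination at its terminal alkyne, then transmetalation with ZnCl2 and Pd(PPh3)4-catalysed coupling with the ring A C21 pentaenyl iodide A2, giving the tris(silyl) ether A3. In its favour, the carbometalation is stereospecific and the coupling retains geometry, so C13'=C14' and C15=C15' would be formed E by mechanism; on chain geometry it is the better plan, since the chosen olefinations rely on thermal correction of cis isomers. Against it, A2 is a light-sensitive iodide that needs a long chain-building sequence on ring A and protection of the tertiary hydroxyl, Me3Al is a strong Lewis acid towards an enyne carrying a second alkyne, and ring A must still be made by another method. On the C6 stereocentre the two plans are therefore equal, and in step count this alternative is clearly longer.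

Alternative 2: The cut is the C6–C7 bond. The dilithio derivative A5 of 5 would add to the carbonyl of the silylated enone A4, giving the ring A propargylic diol A6, which one hydride reduction would convert into 14. In step economy this is better than the chosen plan: about four steps from 1 to 14 instead of nine, with no selenium and no C–H oxidation. Against it, the C6 configuration rests on the facial selectivity of a 1,2-addition controlled by a silyloxy group in a 1,4 relationship. With that group pseudo-equatorial, attack anti to the axial C1 methyl would place the alkynyl group cis to the silyloxy group, which suggests that the unwanted 6-epimer could predominate. The chosen plan instead relays configuration intramolecularly from C4 to C6, but it pays for this with a substrate-controlled reduction at C4, so its stereochemical advantage is real only if step 6 is selective. Both plans use 1 and 5.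

Alternative 3: The cut is the C6'–C7' bond, made last. Triflate 4 would be coupled under Pd(PPh3)4 and CuI with the terminal alkyne of the C31 polyenyne A7 to give the bis(silyl) ether A8, which is identical with 21. In its favour, ring B needs only the two steps to 4, no acetylenic phosphonium salt is required, and the end game is the same single desilylation. The bond and catalyst are those of step 3, so mechanistically the plans are equal. Against it, A7 is a hexaenyne with a terminal alkyne and a free tertiary carbinol that would have to survive copper, amine and the warming a hindered triflate needs, and the whole chain must first be built linearly on ring A. The chosen plan performs the same coupling on two small, robust partners.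

Key step: step 8

Remarks on the chemistry. Carotenoid numbering is used (C1 gem-dimethyl carbon to C6, chain from C7, ring B primed). TBS is tert-butyldimethylsilyl and Piv is 2,2-dimethylpropanoyl. Selenium in 11 is a stereocentre of no consequence and is left undefined. The C3 descriptor changes from R (1 to 7) to S (8 onwards) only because the ring branch priorities change; the centre is never inverted. With selenium cis to the C3 oxygen in 10, a suprafacial shift gives the 3,6-cis arrangement of 13 and of the target.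

## Route

Step 1
Reactants: 1 (4R,6R)-4-hydroxy-2,2,6-trimethylcyclohexan-1-one (actinol)
Product: 2 (4R,6R)-4-(TBS-oxy)-2,2,6-trimethylcyclohexan-1-one
Conditions: TBSCl, imidazole, DMF, rt
Reagents that add atoms: tert-butyldimethylsilyl chloride CC(C)(C)[Si](C)(C)Cl
Why: Imidazole-promoted silylation of a secondary alcohol; the ketone and both stereocentres are untouched.

Step 2
Reactants: 2 (4R,6R)-4-(TBS-oxy)-2,2,6-trimethylcyclohexan-1-one
Product: 4 (4R)-4-(TBS-oxy)-2,6,6-trimethylcyclohex-1-en-1-yl trifluoromethanesulfonate, via lithium enolate 3 (not isolated)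
Conditions: LiN(iPr)2, THF, −78 → 0 °C; PhNTf2, −78 °C → rt; aq. NH4Cl
Reagents that add atoms: N-phenylbis(trifluoromethanesulfonimide) O=S(=O)(N(c1ccccc1)S(=O)(=O)C(F)(F)F)C(F)(F)F
Why: Only one α-carbon carries hydrogen, so a single enolate can form, and O-sulfonylation fixes the tetrasubstituted C5=C6 alkene as an enol triflate; the former C6 stereocentre of actinol is deliberately lost.

Step 3
Reactants: 4 (4R)-4-(TBS-oxy)-2,6,6-trimethylcyclohex-1-en-1-yl trifluoromethanesulfonate; 5 (2E)-3-methylpent-2-en-4-yn-1-ol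
Product: 6 (2E)-5-[(4R)-4-(TBS-oxy)-2,6,6-trimethylcyclohex-1-en-1-yl]-3-methylpent-2-en-4-yn-1-ol
Conditions: Pd(PPh3)4 (5 mol%), CuI (10 mol%), Et3N, DMF, degassed, 50 °C
Reagents that add atoms: none
Why: Sonogashira coupling (oxidative addition of zerovalent palladium to the enol triflate, transmetalation from the copper acetylide, reductive elimination) forms C6–C7; the free primary alcohol is tolerated and the E alkene of 5 is not involved.

Step 4
Reactants: 6 (2E)-5-[(4R)-4-(TBS-oxy)-2,6,6-trimethylcyclohex-1-en-1-yl]-3-methylpent-2-en-4-yn-1-ol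
Product: 7 (2E)-5-[(4R)-4-(TBS-oxy)-2,6,6-trimethylcyclohex-1-en-1-yl]-3-methylpent-2-en-4-yn-1-yl 2,2-dimethylpropanoate
Conditions: PivCl, pyridine, DMAP (cat.), CH2Cl2, 0 °C → rt
Reagents that add atoms: pivaloyl chloride CC(C)(C)C(=O)Cl
Why: Acylation of the unhindered primary allylic alcohol; the pivalate has no benzylic hydrogen, deactivates the C11 hydrogens towards the oxidant of step 5 and is removed by the hydride of step 9 without a separate operation.

Step 5
Reactants: 7 (2E)-5-[(4R)-4-(TBS-oxy)-2,6,6-trimethylcyclohex-1-en-1-yl]-3-methylpent-2-en-4-yn-1-yl 2,2-dimethylpropanoate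
Product: 8 (2E)-5-[(4S)-4-(TBS-oxy)-2,6,6-trimethyl-3-oxocyclohex-1-en-1-yl]-3-methylpent-2-en-4-yn-1-yl 2,2-dimethylpropanoate
Conditions: CrO3, 3,5-dimethylpyrazole, CH2Cl2, −20 °C
Reagents that add atoms: chromium trioxide O=[Cr](=O)=O
Why: Allylic oxidation of a ring methylene to the enone by the CrO3–3,5-dimethylpyrazole complex; C4 is the only secondary allylic position, its intermediate is delocalised over the enyne, the methyl groups react more slowly and the C11 hydrogens are deactivated by the acyloxy group.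

Step 6
Reactants: 8 (2E)-5-[(4S)-4-(TBS-oxy)-2,6,6-trimethyl-3-oxocyclohex-1-en-1-yl]-3-methylpent-2-en-4-yn-1-yl 2,2-dimethylpropanoate
Product: 9 (2E)-5-[(3S,4S)-4-(TBS-oxy)-3-hydroxy-2,6,6-trimethylcyclohex-1-en-1-yl]-3-methylpent-2-en-4-yn-1-yl 2,2-dimethylpropanoate (3,4-trans)
Conditions: NaBH4, CeCl3·7H2O, MeOH, −78 °C
Reagents that add atoms: none
Why: Luche 1,2-reduction; the silyloxy group must be pseudo-equatorial (pseudo-axial it would clash with the axial C1 methyl), so axial hydride delivery anti to the axial C3 hydrogen should give the pseudo-equatorial, 3,4-trans alcohol (new C4 stereocentre, substrate control), and the ester is spared.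

Step 7
Reactants: 9 (2E)-5-[(3S,4S)-4-(TBS-oxy)-3-hydroxy-2,6,6-trimethylcyclohex-1-en-1-yl]-3-methylpent-2-en-4-yn-1-yl 2,2-dimethylpropanoate
Product: 10 (2E)-5-[(3R,4S)-4-(TBS-oxy)-2,6,6-trimethyl-3-(phenylselanyl)cyclohex-1-en-1-yl]-3-methylpent-2-en-4-yn-1-yl 2,2-dimethylpropanoate (3,4-cis)
Conditions: N-(phenylseleno)phthalimide, PBu3, THF, −20 °C → rt
Reagents that add atoms: N-(phenylseleno)phthalimide O=C1c2ccccc2C(=O)N1[Se]c1ccccc1
Why: Grieco–Nicolaou redox condensation: the alcohol is activated as its tributylphosphonium ether and displaced by phenylselenolate in an SN2 step with inversion, turning the trans alcohol into the selenide cis to the silyl ether; SN2' attack at C6 is blocked by the gem-dimethyl and alkynyl groups.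

Step 8
Reactants: 10 (2E)-5-[(3R,4S)-4-(TBS-oxy)-2,6,6-trimethyl-3-(phenylselanyl)cyclohex-1-en-1-yl]-3-methylpent-2-en-4-yn-1-yl 2,2-dimethylpropanoate
Product: 13 (2E)-5-[(1R,4S)-4-(TBS-oxy)-1-hydroxy-2,6,6-trimethylcyclohex-2-en-1-yl]-3-methylpent-2-en-4-yn-1-yl 2,2-dimethylpropanoate, via selenoxide 11 (not isolated), via selenenate 12 (not isolated)
Conditions: 30% aq. H2O2 (3 equiv), pyridine, CH2Cl2, −20 → 10 °C
Reagents that add atoms: hydrogen peroxide OO
Why: H2O2 oxidises the selenide to selenoxide 11, which undergoes a concerted suprafacial [2,3]-sigmatropic shift through a five-membered envelope transition state: the selenoxide oxygen bonds to C6, the C4–Se bond breaks and the alkene moves from C5=C6 to C4=C5, giving selenenate 12. This is the allylic selenoxide–selenenate rearrangement, the selenium counterpart of the Mislow–Evans reaction, and no ring is closed. The new C6 stereocentre is controlled by C4: oxygen can only arrive on the face that carried selenium, which is the face of the C3 silyl ether, so the cis selenide gives the 3,6-cis (6R) carbinol. Regiochemistry is fixed because C6 is the only γ-carbon of the allyl selenoxide. Hydrolysis of 12 in the aqueous pyridine medium removes it from the equilibrium, so the deconjugated tertiary alcohol is obtained under kinetic control although it is the less stable allylic isomer. Syn elimination cannot compete because C5 has no hydrogen and the C3 hydrogen is trans to selenium. The step needs oxidation at selenium only, in the presence of two alkenes, an alkyne and an ester; the much higher nucleophilicity of the selenide, the low temperature and the pyridine buffer should secure this.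

Step 9
Reactants: 13 (2E)-5-[(1R,4S)-4-(TBS-oxy)-1-hydroxy-2,6,6-trimethylcyclohex-2-en-1-yl]-3-methylpent-2-en-4-yn-1-yl 2,2-dimethylpropanoate
Product: 14 (2E,4E)-5-[(1R,4S)-4-(TBS-oxy)-1-hydroxy-2,6,6-trimethylcyclohex-2-en-1-yl]-3-methylpenta-2,4-dien-1-ol
Conditions: NaAlH2(OCH2CH2OMe)2 (Red-Al, 5 equiv), THF, 0 °C → rt; aq. KNaC4H4O6
Reagents that add atoms: none
Why: Alkoxide-directed trans hydroalumination of the propargylic alcohol and protonolysis should give the 7E alkene only, as in the classical reduction of enynyl carbinols to dienols; excess hydride also cleaves the pivalate, while the silyl ether, the C6 stereocentre and the 9E alkene are unaffected.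

Step 10
Reactants: 14 (2E,4E)-5-[(1R,4S)-4-(TBS-oxy)-1-hydroxy-2,6,6-trimethylcyclohex-2-en-1-yl]-3-methylpenta-2,4-dien-1-ol
Product: 16 [(2E,4E)-5-[(1R,4S)-4-(TBS-oxy)-1-hydroxy-2,6,6-trimethylcyclohex-2-en-1-yl]-3-methylpenta-2,4-dien-1-yl]triphenylphosphonium bromide, via allylic bromide 15 (not isolated)
Conditions: CBr4 (1.05 equiv), PPh3, CH2Cl2, −20 °C; then PPh3, MeCN, rt
Reagents that add atoms: tetrabromomethane BrC(Br)(Br)Br; triphenylphosphine c1ccc(cc1)P(c1ccccc1)c1ccccc1
Why: Appel bromination occurs by SN2 at the primary allylic hydroxyl under neutral conditions (the tertiary hydroxyl is too hindered to be activated), and quaternisation of PPh3 by the bromide gives the Wittig salt without exposing the acid-labile C6 carbinol to HBr.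

Step 11
Reactants: 6 (2E)-5-[(4R)-4-(TBS-oxy)-2,6,6-trimethylcyclohex-1-en-1-yl]-3-methylpent-2-en-4-yn-1-ol
Product: 18 [(2E)-5-[(4R)-4-(TBS-oxy)-2,6,6-trimethylcyclohex-1-en-1-yl]-3-methylpent-2-en-4-yn-1-yl]triphenylphosphonium bromide, via allylic bromide 17 (not isolated)
Conditions: CBr4, PPh3, CH2Cl2, −20 °C; then PPh3, MeCN, rt
Reagents that add atoms: tetrabromomethane BrC(Br)(Br)Br; triphenylphosphine c1ccc(cc1)P(c1ccccc1)c1ccccc1
Why: The same Appel bromination and quaternisation; displacement at the primary carbon avoids an allylic cation, so the E geometry of C9'=C10' next to the alkyne should be retained.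

Step 12
Reactants: 18 [(2E)-5-[(4R)-4-(TBS-oxy)-2,6,6-trimethylcyclohex-1-en-1-yl]-3-methylpent-2-en-4-yn-1-yl]triphenylphosphonium bromide; 19 (2E,4E,6E)-2,7-dimethylocta-2,4,6-trienedial
Product: 20 (2E,4E,6E,8E,10E)-13-[(4R)-4-(TBS-oxy)-2,6,6-trimethylcyclohex-1-en-1-yl]-2,7,11-trimethyltrideca-2,4,6,8,10-pentaen-12-ynal
Conditions: 19 (3 equiv), NaOMe, CH2Cl2/MeOH, 0 °C → rt, dark; then heptane, 80 °C
Reagents that add atoms: none
Why: Wittig olefination of the semi-stabilised allylic ylide with an excess of the symmetrical dialdehyde forms C11'=C12' once; the strained 11'-cis isomer formed alongside should revert to E on heating, and the alkenes of 19 are carried through unchanged.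

Step 13
Reactants: 16 [(2E,4E)-5-[(1R,4S)-4-(TBS-oxy)-1-hydroxy-2,6,6-trimethylcyclohex-2-en-1-yl]-3-methylpenta-2,4-dien-1-yl]triphenylphosphonium bromide; 20 (2E,4E,6E,8E,10E)-13-[(4R)-4-(TBS-oxy)-2,6,6-trimethylcyclohex-1-en-1-yl]-2,7,11-trimethyltrideca-2,4,6,8,10-pentaen-12-ynal
Product: 21 (3S,6R,3'R)-3,3'-bis(TBS-oxy)-4,5,7',8'-tetradehydro-5,6-dihydro-β,β-caroten-6-ol
Conditions: NaOMe, CH2Cl2/MeOH, 0 °C → rt, dark, argon; then heptane/EtOAc, 70 °C
Reagents that add atoms: none
Why: A second Wittig olefination forms C11=C12; methoxide is basic enough for the allylic phosphonium salt but should not expel the C6 hydroxyl, and the 11-cis isomer is again thermally labile, so the all-E polyene is expected after brief heating.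

Step 14
Reactants: 21 (3S,6R,3'R)-3,3'-bis(TBS-oxy)-4,5,7',8'-tetradehydro-5,6-dihydro-β,β-caroten-6-ol
Product: 22 (3S,6R,3'R)-4,5,7',8'-tetradehydro-5,6-dihydro-β,β-carotene-3,6,3'-triol (target)
Conditions: Bu4NF, THF, 0 °C → rt, dark, argon
Reagents that add atoms: none
Why: Fluoride cleaves both secondary silyl ethers under non-acidic conditions that the doubly allylic tertiary alcohol and the polyene should tolerate; no stereocentre is involved.

## Compound list

1 | (4R,6R)-4-hydroxy-2,2,6-trimethylcyclohexan-1-one (actinol) | O=C1[C@H](C)C[C@@H](O)CC1(C)C | starting material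
2 | (4R,6R)-4-[(tert-butyldimethylsilyl)oxy]-2,2,6-trimethylcyclohexan-1-one | O=C1[C@H](C)C[C@@H](O[Si](C)(C)C(C)(C)C)CC1(C)C | intermediate
3 | lithium (4R)-4-[(tert-butyldimethylsilyl)oxy]-2,6,6-trimethylcyclohex-1-en-1-olate (not isolated) | [Li]OC1=C(C)C[C@@H](O[Si](C)(C)C(C)(C)C)CC1(C)C | intermediate
4 | (4R)-4-[(tert-butyldimethylsilyl)oxy]-2,6,6-trimethylcyclohex-1-en-1-yl trifluoromethanesulfonate | CC1=C(OS(=O)(=O)C(F)(F)F)C(C)(C)C[C@H](O[Si](C)(C)C(C)(C)C)C1 | intermediate
5 | (2E)-3-methylpent-2-en-4-yn-1-ol | C#C/C(C)=C/CO | starting material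
6 | (2E)-5-[(4R)-4-[(tert-butyldimethylsilyl)oxy]-2,6,6-trimethylcyclohex-1-en-1-yl]-3-methylpent-2-en-4-yn-1-ol | CC1=C(C#C/C(C)=C/CO)C(C)(C)C[C@H](O[Si](C)(C)C(C)(C)C)C1 | intermediate
7 | pivalate of 6 | CC1=C(C#C/C(C)=C/COC(=O)C(C)(C)C)C(C)(C)C[C@H](O[Si](C)(C)C(C)(C)C)C1 | intermediate
8 | (2E)-5-[(4S)-4-[(tert-butyldimethylsilyl)oxy]-2,6,6-trimethyl-3-oxocyclohex-1-en-1-yl]-3-methylpent-2-en-4-yn-1-yl 2,2-dimethylpropanoate | CC1=C(C#C/C(C)=C/COC(=O)C(C)(C)C)C(C)(C)C[C@H](O[Si](C)(C)C(C)(C)C)C1=O | intermediate
9 | (2E)-5-[(3S,4S)-4-[(tert-butyldimethylsilyl)oxy]-3-hydroxy-2,6,6-trimethylcyclohex-1-en-1-yl]-3-methylpent-2-en-4-yn-1-yl 2,2-dimethylpropanoate (3,4-trans) | CC1=C(C#C/C(C)=C/COC(=O)C(C)(C)C)C(C)(C)C[C@H](O[Si](C)(C)C(C)(C)C)[C@H]1O | intermediate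
10 | (2E)-5-[(3R,4S)-4-[(tert-butyldimethylsilyl)oxy]-2,6,6-trimethyl-3-(phenylselanyl)cyclohex-1-en-1-yl]-3-methylpent-2-en-4-yn-1-yl 2,2-dimethylpropanoate (3,4-cis) | CC1=C(C#C/C(C)=C/COC(=O)C(C)(C)C)C(C)(C)C[C@H](O[Si](C)(C)C(C)(C)C)[C@@H]1[Se]c1ccccc1 | intermediate
11 | Se-oxide of 10, mixture at selenium (not isolated) | CC1=C(C#C/C(C)=C/COC(=O)C(C)(C)C)C(C)(C)C[C@H](O[Si](C)(C)C(C)(C)C)[C@@H]1[Se](=O)c1ccccc1 | intermediate
12 | (2E)-5-[(1R,4S)-4-[(tert-butyldimethylsilyl)oxy]-2,6,6-trimethyl-1-[(phenylselanyl)oxy]cyclohex-2-en-1-yl]-3-methylpent-2-en-4-yn-1-yl 2,2-dimethylpropanoate (not isolated) | CC1=C[C@@H](O[Si](C)(C)C(C)(C)C)CC(C)(C)[C@]1(O[Se]c1ccccc1)C#C/C(C)=C/COC(=O)C(C)(C)C | intermediate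
13 | (2E)-5-[(1R,4S)-4-[(tert-butyldimethylsilyl)oxy]-1-hydroxy-2,6,6-trimethylcyclohex-2-en-1-yl]-3-methylpent-2-en-4-yn-1-yl 2,2-dimethylpropanoate | CC1=C[C@@H](O[Si](C)(C)C(C)(C)C)CC(C)(C)[C@]1(O)C#C/C(C)=C/COC(=O)C(C)(C)C | intermediate
14 | (2E,4E)-5-[(1R,4S)-4-[(tert-butyldimethylsilyl)oxy]-1-hydroxy-2,6,6-trimethylcyclohex-2-en-1-yl]-3-methylpenta-2,4-dien-1-ol | CC1=C[C@@H](O[Si](C)(C)C(C)(C)C)CC(C)(C)[C@]1(O)/C=C/C(C)=C/CO | intermediate
15 | (1R,4S)-1-[(1E,3E)-5-bromo-3-methylpenta-1,3-dien-1-yl]-4-[(tert-butyldimethylsilyl)oxy]-2,6,6-trimethylcyclohex-2-en-1-ol (not isolated) | CC1=C[C@@H](O[Si](C)(C)C(C)(C)C)CC(C)(C)[C@]1(O)/C=C/C(C)=C/CBr | intermediate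
16 | [(2E,4E)-5-[(1R,4S)-4-[(tert-butyldimethylsilyl)oxy]-1-hydroxy-2,6,6-trimethylcyclohex-2-en-1-yl]-3-methylpenta-2,4-dien-1-yl]triphenylphosphonium bromide | CC1=C[C@@H](O[Si](C)(C)C(C)(C)C)CC(C)(C)[C@]1(O)/C=C/C(C)=C/C[P+](c1ccccc1)(c1ccccc1)c1ccccc1.[Br-] | intermediate
17 | (2E)-5-[(4R)-4-[(tert-butyldimethylsilyl)oxy]-2,6,6-trimethylcyclohex-1-en-1-yl]-3-methylpent-2-en-4-yn-1-yl bromide (not isolated) | CC1=C(C#C/C(C)=C/CBr)C(C)(C)C[C@H](O[Si](C)(C)C(C)(C)C)C1 | intermediate
18 | [(2E)-5-[(4R)-4-[(tert-butyldimethylsilyl)oxy]-2,6,6-trimethylcyclohex-1-en-1-yl]-3-methylpent-2-en-4-yn-1-yl]triphenylphosphonium bromide | CC1=C(C#C/C(C)=C/C[P+](c2ccccc2)(c2ccccc2)c2ccccc2)C(C)(C)C[C@H](O[Si](C)(C)C(C)(C)C)C1.[Br-] | intermediate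
19 | (2E,4E,6E)-2,7-dimethylocta-2,4,6-trienedial | O=C/C(C)=C/C=C/C=C(\C)C=O | starting material
20 | (2E,4E,6E,8E,10E)-13-[(4R)-4-[(tert-butyldimethylsilyl)oxy]-2,6,6-trimethylcyclohex-1-en-1-yl]-2,7,11-trimethyltrideca-2,4,6,8,10-pentaen-12-ynal | O=C/C(C)=C/C=C/C=C(C)/C=C/C=C(\C)C#CC1=C(C)C[C@@H](O[Si](C)(C)C(C)(C)C)CC1(C)C | intermediate
21 | (3S,6R,3'R)-3,3'-bis[(tert-butyldimethylsilyl)oxy]-4,5,7',8'-tetradehydro-5,6-dihydro-β,β-caroten-6-ol | CC1=C[C@@H](O[Si](C)(C)C(C)(C)C)CC(C)(C)[C@]1(O)/C=C/C(C)=C/C=C/C(C)=C/C=C/C=C(C)/C=C/C=C(\C)C#CC1=C(C)C[C@@H](O[Si](C)(C)C(C)(C)C)CC1(C)C | intermediate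
22 | (3S,6R,3'R)-4,5,7',8'-tetradehydro-5,6-dihydro-β,β-carotene-3,6,3'-triol | CC1=C[C@@H](O)CC(C)(C)[C@]1(O)/C=C/C(C)=C/C=C/C(C)=C/C=C/C=C(C)/C=C/C=C(\C)C#CC1=C(C)C[C@@H](O)CC1(C)C | target

Total step count: 14. Longest linear sequence: 12 steps (steps 1 to 10, 13 and 14); the ring B branch from 6 is steps 11 and 12.

## Least certain steps

Step 8 (key step). The most likely failure is over-oxidation: benzeneseleninic acid and H2O2 form a peracid-like oxidant that could epoxidise the new allylic alcohol or the enyne. Also, any loss of configurational purity at C4 from step 7 is copied to C6, because the shift is stereospecific. The fallback uses sulfur and separates the oxidation from the rearrangement. Setting out from 9, N-(phenylthio)succinimide and PBu3 should give, with inversion, the cis sulfide (2E)-5-[(3R,4S)-4-(TBS-oxy)-2,6,6-trimethyl-3-(phenylsulfanyl)cyclohex-1-en-1-yl]-3-methylpent-2-en-4-yn-1-yl 2,2-dimethylpropanoate F1. One equivalent of mCPBA at −78 °C would give its S-oxide F2. Warming F2 with Et2NH in MeOH (Mislow–Evans conditions, the amine draining the sulfenate) would release the alcohol with no oxidant present and return to the route at 13.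

Step 5. The most likely failure is poor site selectivity of the C–H oxidation: attack at the C18 or C19 methyl groups or at the enyne, with C4 deactivated by the neighbouring C–O bond. The fallback installs the C4 oxygen on the ring before the coupling. Setting out from 2, Saegusa dehydrogenation (LiN(iPr)2, Me3SiCl; then Pd(OAc)2, MeCN) gives the enone (4S)-4-(TBS-oxy)-2,6,6-trimethylcyclohex-2-en-1-one F3. Nucleophilic epoxidation (H2O2, NaOH, MeOH, 0 °C) anti to the silyloxy group gives the epoxy ketone (1R,5S,6R)-5-(TBS-oxy)-1,3,3-trimethyl-7-oxabicyclo[4.1.0]heptan-2-one F4. Two-electron opening of the α C–O bond (LiC10H8, lithium naphthalenide, THF, −78 °C) and trapping of the enolate with PhNTf2 gives (3S,4S)-4-(TBS-oxy)-3-hydroxy-2,6,6-trimethylcyclohex-1-en-1-yl trifluoromethanesulfonate F5, with the C4 oxygen trans to the silyl ether. Sonogashira coupling with 5 gives the diol (2E)-5-[(3S,4S)-4-(TBS-oxy)-3-hydroxy-2,6,6-trimethylcyclohex-1-en-1-yl]-3-methylpent-2-en-4-yn-1-ol F6. Pivaloylation of its primary hydroxyl (PivCl, pyridine, −20 °C) returns to the route at 9, bypassing steps 5 and 6.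

Step 6. The most likely failure is poor facial selectivity of hydride delivery, since an equatorial α-oxygen substituent can erode the preference for axial attack. The fallback makes the other epimer on purpose and inverts it. Setting out from 8, LiBH(sBu)3 (THF, −78 °C) should attack equatorially to give the cis alcohol (2E)-5-[(3R,4S)-4-(TBS-oxy)-3-hydroxy-2,6,6-trimethylcyclohex-1-en-1-yl]-3-methylpent-2-en-4-yn-1-yl 2,2-dimethylpropanoate F7. Mitsunobu reaction (4-nitrobenzoic acid, PPh3, DIAD) gives the trans (3S,4S) 4-nitrobenzoate F8. K2CO3 in MeOH at 0 °C should cleave the activated aryl ester faster than the pivalate and return to the route at 9.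

Step 7. The most likely failure is slow displacement, because the nucleophile must enter cis to the bulky silyl ether; ionisation of the allylic oxyphosphonium ion, with capture on the open face or loss of a proton, could then compete. The fallback separates activation from displacement and uses a free selenolate. Setting out from 9, MsCl and Et3N (CH2Cl2, −30 °C) give the methanesulfonate of 9 F9, used crude. NaSePh, generated from PhSeSePh and NaBH4 in EtOH/THF at 0 °C, should displace it with inversion and return to the route at 10.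

Step 13. The most likely failure is vinylogous elimination of the C6 hydroxyl from the ylide, whose carbanion is delocalised to C7 next to the carbinol carbon, or decomposition of salt 16. The fallback reverses the polarity of the coupling. Setting out from 14, MnO2 (CH2Cl2, rt) gives the aldehyde (2E,4E)-5-[(1R,4S)-4-(TBS-oxy)-1-hydroxy-2,6,6-trimethylcyclohex-2-en-1-yl]-3-methylpenta-2,4-dienal F10. Setting out from 20, NaBH4 gives the C25 alcohol (2E,4E,6E,8E,10E)-13-[(4R)-4-(TBS-oxy)-2,6,6-trimethylcyclohex-1-en-1-yl]-2,7,11-trimethyltrideca-2,4,6,8,10-pentaen-12-yn-1-ol F11. CBr4/PPh3 and then PPh3 convert it into the corresponding triphenylphosphonium bromide F12. Wittig reaction of F12 with F10 (NaOMe, CH2Cl2/MeOH) forms the same C11=C12 bond and returns to the route at 21.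

## Further compounds

F1 | step 8 | (2E)-5-[(3R,4S)-4-[(tert-butyldimethylsilyl)oxy]-2,6,6-trimethyl-3-(phenylsulfanyl)cyclohex-1-en-1-yl]-3-methylpent-2-en-4-yn-1-yl 2,2-dimethylpropanoate | CC1=C(C#C/C(C)=C/COC(=O)C(C)(C)C)C(C)(C)C[C@H](O[Si](C)(C)C(C)(C)C)[C@@H]1Sc1ccccc1
F2 | step 8 | S-oxide of F1, mixture at sulfur | CC1=C(C#C/C(C)=C/COC(=O)C(C)(C)C)C(C)(C)C[C@H](O[Si](C)(C)C(C)(C)C)[C@@H]1S(=O)c1ccccc1
F3 | step 5 | (4S)-4-[(tert-butyldimethylsilyl)oxy]-2,6,6-trimethylcyclohex-2-en-1-one | CC1=C[C@@H](O[Si](C)(C)C(C)(C)C)CC(C)(C)C1=O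
F4 | step 5 | (1R,5S,6R)-5-[(tert-butyldimethylsilyl)oxy]-1,3,3-trimethyl-7-oxabicyclo[4.1.0]heptan-2-one | CC1(C)C[C@H](O[Si](C)(C)C(C)(C)C)[C@H]2O[C@@]2(C)C1=O
F5 | step 5 | (3S,4S)-4-[(tert-butyldimethylsilyl)oxy]-3-hydroxy-2,6,6-trimethylcyclohex-1-en-1-yl trifluoromethanesulfonate | CC1=C(OS(=O)(=O)C(F)(F)F)C(C)(C)C[C@H](O[Si](C)(C)C(C)(C)C)[C@H]1O
F6 | step 5 | (2E)-5-[(3S,4S)-4-[(tert-butyldimethylsilyl)oxy]-3-hydroxy-2,6,6-trimethylcyclohex-1-en-1-yl]-3-methylpent-2-en-4-yn-1-ol | CC1=C(C#C/C(C)=C/CO)C(C)(C)C[C@H](O[Si](C)(C)C(C)(C)C)[C@H]1O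
F7 | step 6 | (2E)-5-[(3R,4S)-4-[(tert-butyldimethylsilyl)oxy]-3-hydroxy-2,6,6-trimethylcyclohex-1-en-1-yl]-3-methylpent-2-en-4-yn-1-yl 2,2-dimethylpropanoate (3,4-cis) | CC1=C(C#C/C(C)=C/COC(=O)C(C)(C)C)C(C)(C)C[C@H](O[Si](C)(C)C(C)(C)C)[C@@H]1O
F8 | step 6 | (3S,4S) 4-nitrobenzoate of 9 (3,4-trans) | CC1=C(C#C/C(C)=C/COC(=O)C(C)(C)C)C(C)(C)C[C@H](O[Si](C)(C)C(C)(C)C)[C@H]1OC(=O)c1ccc(cc1)[N+](=O)[O-]
F9 | step 7 | methanesulfonate of 9 (3,4-trans) | CC1=C(C#C/C(C)=C/COC(=O)C(C)(C)C)C(C)(C)C[C@H](O[Si](C)(C)C(C)(C)C)[C@H]1OS(C)(=O)=O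
F10 | step 13 | (2E,4E)-5-[(1R,4S)-4-[(tert-butyldimethylsilyl)oxy]-1-hydroxy-2,6,6-trimethylcyclohex-2-en-1-yl]-3-methylpenta-2,4-dienal | CC1=C[C@@H](O[Si](C)(C)C(C)(C)C)CC(C)(C)[C@]1(O)/C=C/C(C)=C/C=O
F11 | step 13 | (2E,4E,6E,8E,10E)-13-[(4R)-4-[(tert-butyldimethylsilyl)oxy]-2,6,6-trimethylcyclohex-1-en-1-yl]-2,7,11-trimethyltrideca-2,4,6,8,10-pentaen-12-yn-1-ol | OC/C(C)=C/C=C/C=C(C)/C=C/C=C(\C)C#CC1=C(C)C[C@@H](O[Si](C)(C)C(C)(C)C)CC1(C)C
F12 | step 13 | triphenylphosphonium bromide derived from F11 | [Br-].c1ccccc1[P+](c1ccccc1)(c1ccccc1)C/C(C)=C/C=C/C=C(C)/C=C/C=C(\C)C#CC1=C(C)C[C@@H](O[Si](C)(C)C(C)(C)C)CC1(C)C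
A1 | alternative 1 | ring B C18 dienediyne with terminal C13'≡C14' alkyne, 3'-silyl ether | C#C/C=C/C=C(\C)C#CC1=C(C)C[C@@H](O[Si](C)(C)C(C)(C)C)CC1(C)C
A2 | alternative 1 | ring A C21 pentaenyl iodide, 3-O-TBS, 6-O-trimethylsilyl | CC1=C[C@@H](O[Si](C)(C)C(C)(C)C)CC(C)(C)[C@]1(O[Si](C)(C)C)/C=C/C(C)=C/C=C/C(C)=C/C=C/I
A3 | alternative 1 | target as its tris(silyl) ether | CC1=C[C@@H](O[Si](C)(C)C(C)(C)C)CC(C)(C)[C@]1(O[Si](C)(C)C)/C=C/C(C)=C/C=C/C(C)=C/C=C/C=C(C)/C=C/C=C(\C)C#CC1=C(C)C[C@@H](O[Si](C)(C)C(C)(C)C)CC1(C)C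
A4 | alternative 2 | (4S)-4-[(tert-butyldimethylsilyl)oxy]-2,6,6-trimethylcyclohex-2-en-1-one | CC1=C[C@@H](O[Si](C)(C)C(C)(C)C)CC(C)(C)C1=O
A5 | alternative 2 | dilithio derivative of 5 (acetylide and alkoxide) | [Li]C#C/C(C)=C/CO[Li]
A6 | alternative 2 | ring A C15 propargylic diol, C3 silyl ether | CC1=C[C@@H](O[Si](C)(C)C(C)(C)C)CC(C)(C)[C@]1(O)C#C/C(C)=C/CO
A7 | alternative 3 | C31 polyenyne with ring A and a terminal C7' alkyne | CC1=C[C@@H](O[Si](C)(C)C(C)(C)C)CC(C)(C)[C@]1(O)/C=C/C(C)=C/C=C/C(C)=C/C=C/C=C(C)/C=C/C=C(\C)C#C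
A8 | alternative 3 | target as its 3,3'-bis(silyl) ether (identical with 21) | CC1=C[C@@H](O[Si](C)(C)C(C)(C)C)CC(C)(C)[C@]1(O)/C=C/C(C)=C/C=C/C(C)=C/C=C/C=C(C)/C=C/C=C(\C)C#CC1=C(C)C[C@@H](O[Si](C)(C)C(C)(C)C)CC1(C)C
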